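The trap in this flask is to forecast each substrate on its own and then subtract: the excess hangs on a difference between two remainders, and an error in either lands wholly in that difference. Treat the gap as the thing you reckon.

| setting | Tuesday's | Thursday's | flask |
|---|---|---|---|
| left-handed substrate | 6.7 mM | 15 mM | 10 mM |
| right-handed substrate | 6.7 mM | 15 mM | 10 mM |
| gas | 3.8 mM (held) | 3.8 mM (held) | 3.8 mM (held) |
| precatalyst | 10 µM | 10 µM | 10 µM |
| remark | run made earlier | run made earlier |  |
| time |  |  | 50 min |

| run | time / min | right-handed substrate / % | left-handed substrate / % | left-handed product / % |
|---|---|---|---|---|
| Tuesday's | 5.00 | 52 | 51 | 1 |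
| Tuesday's | 12.0 | 48 | 43 | 6 |
| Tuesday's | 25.0 | 44 | 34 | 16 |
| Tuesday's | 60.0 | 25 | 10 | 42 |
| Thursday's | 5.00 | 52 | 48 | 0 |
| Thursday's | 12.0 | 51 | 48 | 2 |
| Thursday's | 25.0 | 46 | 47 | 6 |
| Thursday's | 60.0 | 37 | 31 | 17 |

(each reading ± 1.5 percentage points)

- whether the excess of right-handed substrate over left-handed substrate among what is left of the two reaches 90% by 50 min (no / yes)
- the highest excess of right-handed substrate over left-handed substrate among what is left of the two up to 50 min

- free catalyst is single-handed; left-handed substrate and right-handed substrate are mirror images of each other, charged as a racemate, each of them at the stated concentration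
- at the start none of the gas is in solution

This is a kinetic resolution, so write the excess as gap yield times consumed share, divided by the share remaining. An error of 10% in the yield moves the excess by 10%, whereas an error in the consumed share counts for more, since it also changes the remainder. Gas and precatalyst stand the same in both runs and this flask, so they need no number of their own.

Now the numbers, from the last readings. Tuesday's run gives 0.231 and Thursday's 0.188, so I take 0.209 as the gap yield, the gap between right-handed and left-handed substrate per part of the charge consumed. Rescaled to this flask's charge, the consumption at 60.0 min reads 43.6% and 48.0%. Taken proportional to time, which flatters it slightly given the slow start, that is 38.1% by 50 min. Here a share error counts 1.62 times. My excess is 12.9%. Reaching 90% at this yield takes a consumed share of 81.1%, twice what I expect, so the answer I commit to is no.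

The forecast says no and 16%, above mine: “It rises steadily, so the maximum falls at 50 min”.

The flask gives no and 15.6%.

    free catalyst + left-handed substrate ⇌ catalyst intermediate A (K = 270 /M, k = 9700 /M/s)
    free catalyst + right-handed substrate ⇌ catalyst intermediate B (K = 1100 /M, k = 11000 /M/s)
    coupling partner + catalyst intermediate A → free catalyst + left-handed product (k = 4200 /M/s)
    coupling partner + catalyst intermediate B → free catalyst + right-handed product (k = 370 /M/s)
    left-handed substrate ⇌ right-handed substrate (k = 1.50 × 10⁻⁴ /s)
    gas ⇌ coupling partner, rate k6*(csat - [coupling partner]) (kL = 8.20 × 10⁻⁴ /s)
    coupling partner + precatalyst → free catalyst + spent reagent (k = 0.780 /M/s)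

At 50.0 min the flask has consumed 37.3% of its charge, at a gap yield of 0.262. Read the same flask at 2.0 h and the consumed share is 92.7%, past the 81.1% reckoned above, yet the excess stays under 90%. The carried yield would give 265% there, an impossible figure for an excess. At 2.0 h the flask holds 6.13% right-handed substrate against 1.15% left-handed, a gap yield of 0.0537 and an excess of 68.3%.

The numbers in the tables were computed with made-up constants, and the scatter is random.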